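**Retrosynthetic overview**

1. Target 23 ⇒ ketol 22 by the C3–C4 bond. The seven-membered vinylogous ester ring of 22 (C10–C1(=O)–C2=C3–O–C6–C5, a 6,7-dihydrooxepin-4(5H)-one) holds the acceptor carbon C3 across the ring from the isopropenyl group on C5, so one tertiary radical at C4 closes the tetrahydrofuran and the cyclohexanone ring together.
2. Ring D: methyl addition to a 15,16-dione made from ketone 19, which comes from 5-exo radical closure (C16–C13) of a bromoacetyl group onto the ring C cyclohexene.
3. Ring C with C8/C9: Diels–Alder reaction of butadiene with the 3-acetyl-5,6-dihydropyran-2-one 14, whose δ-lactone ring is closed by condensing an acetoacetate on C20–O with the masked aldehyde C9.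
4. Oxepinone: two-carbon ring expansion of γ-lactone 7 (acetylide addition, 7-endo oxa-Michael). C10 is set by two enolate alkylations anti to the C5 isopropenyl group, and C5 by Rh/BINAP conjugate addition to furan-2(5H)-one.
5. Ring order: γ-lactone template → oxepinone → δ-lactone → ring C → ring D → ring A plus tetrahydrofuran (last step).

Key step: step 16

Remark: locants C1–C20 are kaurane-type locants of the target (C7/C20 = lactone carbonyl and its OCH2, C15/C16 = ketol carbons); the absolute sense of step 1 is assumed to follow the established model for Rh/BINAP additions to cyclic enones and unsaturated lactones.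

**Route**

Step 1
Reactants: 1 furan-2(5H)-one; 2 potassium trifluoro(prop-1-en-2-yl)borate
Product: 3 (R)-4-(prop-1-en-2-yl)dihydrofuran-2(3H)-one
Conditions: [Rh(cod)2]BF4 (3 mol %), (R)-BINAP (3.3 mol %), PhMe/H2O 10:1, 100 °C
Reagents that add atoms: none
Why: Hayashi–Miyaura rhodium-catalysed asymmetric 1,4-addition of an alkenylboron reagent to an unsaturated lactone, in which the (R)-BINAP complex should deliver the isopropenyl group to the face that gives the (R)-centre (C5), by analogy with cyclic enones.

Step 2
Reactants: 3 (R)-4-(prop-1-en-2-yl)dihydrofuran-2(3H)-one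
Product: 4 (3R,4R)-3-(hydroxymethyl)-4-(prop-1-en-2-yl)dihydrofuran-2(3H)-one
Conditions: LiN(iPr)2, THF, −78 °C; CH2O (gas, from cracked paraformaldehyde), −78 → −40 °C; AcOH
Reagents that add atoms: formaldehyde, C=O
Why: aldol reaction of the lactone lithium enolate with monomeric formaldehyde, the electrophile entering anti to the isopropenyl group to give the trans lactone (this centre is re-formed in step 4).

Step 3
Reactants: 4 (3R,4R)-3-(hydroxymethyl)-4-(prop-1-en-2-yl)dihydrofuran-2(3H)-one
Product: 5 (3R,4R)-3-[(tert-butyldimethylsilyloxy)methyl]-4-(prop-1-en-2-yl)dihydrofuran-2(3H)-one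
Conditions: t-BuMe2SiCl, imidazole, DMF, rt
Reagents that add atoms: tert-butyldimethylsilyl chloride, CC(C)(C)[Si](C)(C)Cl
Why: standard silylation of a primary alcohol, protecting the C20 oxygen through the enolate and acetylide steps.

Step 4
Reactants: 5 (3R,4R)-3-[(tert-butyldimethylsilyloxy)methyl]-4-(prop-1-en-2-yl)dihydrofuran-2(3H)-one
Product: 7 (3S,4S)-3-[(tert-butyldimethylsilyloxy)methyl]-3-(dimethoxymethyl)-4-(prop-1-en-2-yl)dihydrofuran-2(3H)-one, via silyl ketene acetal 6 (not isolated)
Conditions: LiN(iPr)2, Me3SiCl (internal quench), THF, −78 °C; then HC(OMe)3, Me3SiOTf (10 mol %), CH2Cl2, −78 °C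
Reagents that add atoms: trimethyl orthoformate, COC(OC)OC; chlorotrimethylsilane, C[Si](C)(C)Cl (silyl group present in 6 only)
Why: Mukaiyama-type alkylation of the silyl ketene acetal by the dimethoxycarbenium ion should install the masked formyl carbon C9 anti to the isopropenyl group, which fixes the quaternary centre C10 with CH2OSi cis to isopropenyl, and the internal silyl quench avoids β-elimination of silyloxide from the lithium enolate.

Step 5
Reactants: 7 (3S,4S)-3-[(tert-butyldimethylsilyloxy)methyl]-3-(dimethoxymethyl)-4-(prop-1-en-2-yl)dihydrofuran-2(3H)-one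
Product: 8 4-[(tert-butyldimethylsilyloxy)methyl]-4-(dimethoxymethyl)-6-hydroxy-5-(prop-1-en-2-yl)hex-1-yn-3-one
Conditions: HC≡CLi (from HC≡CH and n-BuLi), THF, −78 → −40 °C; AcOH
Reagents that add atoms: acetylene (as its lithium salt), C#C
Why: addition of lithium acetylide to a lactone, where the tetrahedral lithium lactolate should persist at low temperature and so prevent a second addition, opening to the hydroxy ynone (in equilibrium with its lactol) on work-up.

Step 6
Reactants: 8 4-[(tert-butyldimethylsilyloxy)methyl]-4-(dimethoxymethyl)-6-hydroxy-5-(prop-1-en-2-yl)hex-1-yn-3-one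
Product: 9 5-[(tert-butyldimethylsilyloxy)methyl]-5-(dimethoxymethyl)-6-(prop-1-en-2-yl)-6,7-dihydrooxepin-4(5H)-one
Conditions: Cs2CO3 (0.2 equiv), MeCN (0.01 M), rt
Reagents that add atoms: none
Why: intramolecular oxa-Michael addition (7-endo-dig) of the C6 alkoxide to the ynone β-carbon, favoured by the quaternary C10 and substituted C5 (gem-disubstituent effect), while lactol formation is reversible and feeds the same product; no acid is used so the acetal and the free hydroxyl do not exchange.

Step 7
Reactants: 9 5-[(tert-butyldimethylsilyloxy)methyl]-5-(dimethoxymethyl)-6-(prop-1-en-2-yl)-6,7-dihydrooxepin-4(5H)-one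
Product: 10 5-(dimethoxymethyl)-5-(hydroxymethyl)-6-(prop-1-en-2-yl)-6,7-dihydrooxepin-4(5H)-one
Conditions: Bu4NF, AcOH (1:1), THF, 0 °C
Reagents that add atoms: none
Why: fluoride desilylation buffered with acetic acid, so that no free alkoxide is available to attack C3 and switch the vinylogous ester to the six-membered isomer.

Step 8
Reactants: 10 5-(dimethoxymethyl)-5-(hydroxymethyl)-6-(prop-1-en-2-yl)-6,7-dihydrooxepin-4(5H)-one; 11 2,2,6-trimethyl-4H-1,3-dioxin-4-one
Product: 12 acetoacetate ester of 10
Conditions: PhMe, 110 °C
Reagents that add atoms: none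
Why: neutral acetoacetylation by thermal retro-[4+2] of the dioxinone to acetylketene and its capture by the neopentyl alcohol.

Step 9
Reactants: 12 acetoacetate ester of 10
Product: 14 spiro 3-acetyl-5,6-dihydro-2H-pyran-2-one dienophile, via methoxy aldol lactone 13 (not isolated)
Conditions: TiCl4 (2.2 equiv), Et3N (4 equiv), CH2Cl2, −78 → 0 °C
Reagents that add atoms: none
Why: intramolecular Knoevenagel-type condensation in which the titanium enolate of the β-keto ester adds to the oxocarbenium ion released from the acetal (Mukaiyama-type aldol) and methanol is then lost by E1cB elimination, closing the δ-lactone ring.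

Step 10
Reactants: 14 spiro 3-acetyl-5,6-dihydro-2H-pyran-2-one dienophile; 15 buta-1,3-diene
Product: 16 cis-fused cyclohexene δ-lactone with acetyl on C8
Conditions: ZnCl2 (1 equiv), CH2Cl2, −20 °C → rt, sealed tube
Reagents that add atoms: none
Why: Lewis acid-promoted Diels–Alder reaction of a doubly activated α-acyl unsaturated lactone, where suprafacial addition makes the lactone cis-fused to ring C (acetyl anti to C10) and the diene should approach the face of C8=C9 flanked by the flat C1 carbonyl and not by C5–H, setting C8 and C9 relative to C10.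

Step 11
Reactants: 16 cis-fused cyclohexene δ-lactone with acetyl on C8
Product: 18 bromoacetyl ketone, via trimethylsilyl enol ether 17 (not isolated)
Conditions: Me3SiOTf, Et3N, CH2Cl2, 0 °C; then NBS, THF, −78 °C
Reagents that add atoms: N-bromosuccinimide, O=C1CCC(=O)N1Br; trimethylsilyl trifluoromethanesulfonate, C[Si](C)(C)OS(=O)(=O)C(F)(F)F (silyl group present in 17 only)
Why: soft enolization of the only enolizable ketone (C8 is quaternary) and electrophilic bromination of the silyl enol ether, which is far more nucleophilic than the push–pull C2=C3 or the isolated alkenes.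

Step 12
Reactants: 18 bromoacetyl ketone
Product: 19 bicyclo[3.2.1]octan-15-one (ring D closed)
Conditions: Bu3SnH, AIBN (cat.), PhH (0.01 M), 80 °C, syringe pump
Reagents that add atoms: none
Why: tin hydride-mediated 5-exo-trig cyclization of the α-keto radical (C16) onto C13 of the cyclohexene, the acyl group on C8 being 1,3-diaxially disposed to C13 so that the tether fixes C13, with the C12 radical quenched by Bu3SnH.

Step 13
Reactants: 19 bicyclo[3.2.1]octan-15-one
Product: 20 16-hydroxy-15-ketone (C16 epimers)
Conditions: KN(SiMe3)2, THF, −78 °C; 2-(phenylsulfonyl)-3-phenyloxaziridine; AcOH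
Reagents that add atoms: 2-(phenylsulfonyl)-3-phenyloxaziridine, O=S(=O)(c1ccccc1)N1OC1c1ccccc1
Why: Davis α-hydroxylation of the potassium enolate, which can form only toward C16 because C8 is quaternary and the vinylogous ester has no acidic hydrogen; the C16 configuration is immaterial as it is oxidized in step 14.

Step 14
Reactants: 20 16-hydroxy-15-ketone
Product: 21 15,16-dione
Conditions: Dess–Martin periodinane, CH2Cl2, rt
Reagents that add atoms: none
Why: Dess–Martin oxidation of the secondary α-ketol to a 1,2-dione that cannot enolize (C13 is a bridgehead, C8 is quaternary).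

Step 15
Reactants: 21 15,16-dione
Product: 22 16-hydroxy-16-methyl-15-ketone (key-step precursor)
Conditions: MeMgBr (1.05 equiv), THF, −78 °C; aq NH4Cl
Reagents that add atoms: methylmagnesium bromide, C[Mg]Br
Why: Grignard addition to the more accessible carbonyl of the α-diketone (C16, next to the CH bridgehead and not C15 next to quaternary C8) from the exo face (side of the C14 methylene bridge), which should give the carbinol with methyl exo and hydroxyl toward the C11–C12 bridge as required, the vinylogous ester and lactone carbonyls being much less electrophilic at −78 °C.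

Step 16
Reactants: 22 16-hydroxy-16-methyl-15-ketone (key-step precursor)
Product: 23 target CNP0538153.1
Conditions: Fe(acac)3 (30 mol %), PhSiH3 (2.5 equiv, slow addition), EtOH/(CH2OH)2 5:1, degassed, 0.01 M, 60 °C
Reagents that add atoms: none
Why: Hydrogen-atom transfer from a trivalent iron hydride to the terminal CH2 of the isopropenyl group, the only unconjugated 1,1-disubstituted alkene, gives the tertiary C4 radical, which adds to C3 of the vinylogous ester; the resulting C2 α-keto radical is reduced by divalent iron to the enolate and protonated by ethanol. The closest known reaction types are the Fe(acac)3/PhSiH3 reductive olefin–enone coupling (hydrogen-atom-transfer-initiated Giese cyclization that forms quaternary carbons) and the 5-exo cyclization of alkyl radicals onto β-alkoxy enones and acrylates. The single C3–C4 bond closes the tetrahydrofuran ring (O, C3, C4, C5, C6) in the 5-exo-trig mode and the cyclohexanone ring (C1, C2, C3, C4, C5, C10) in the 6-endo-trig mode, stitching the seven-membered ring into the 6-oxabicyclo[3.2.1]octan-2-one. C3 is the only new stereocentre and is dictated by the tether, since C4 is held on one face of the oxepinone by the C5 centre and the one-carbon bridge can only form cis; C4 is not stereogenic and C5 and C10 are untouched. The step needs attack at C3 and not at C2, and cyclization faster than reduction of the radical: the nucleophilic tertiary radical is polarity-matched with the electrophilic β-carbon C3 (giving the carbonyl-stabilized radical), and high dilution with slow silane delivery should suppress simple hydrogenation.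

**Compound list**

1 | furan-2(5H)-one | O=C1C=CCO1 | starting material
2 | potassium trifluoro(prop-1-en-2-yl)borate | [K+].CC(=C)[B-](F)(F)F | starting material
3 | (R)-4-(prop-1-en-2-yl)dihydrofuran-2(3H)-one | O=C1C[C@H](C(C)=C)CO1 | intermediate
4 | (3R,4R)-3-(hydroxymethyl)-4-(prop-1-en-2-yl)dihydrofuran-2(3H)-one, trans | O=C1[C@@H](CO)[C@H](C(C)=C)CO1 | intermediate
5 | (3R,4R)-3-[(tert-butyldimethylsilyloxy)methyl]-4-(prop-1-en-2-yl)dihydrofuran-2(3H)-one | O=C1[C@@H](CO[Si](C)(C)C(C)(C)C)[C@H](C(C)=C)CO1 | intermediate
6 | cyclic silyl ketene acetal of 5: 4-[(tert-butyldimethylsilyloxy)methyl]-3-(prop-1-en-2-yl)-5-(trimethylsilyloxy)-2,3-dihydrofuran, C3 centre unchanged | C[Si](C)(C)OC1=C(CO[Si](C)(C)C(C)(C)C)[C@H](C(C)=C)CO1 | intermediate (not isolated)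
7 | (3S,4S)-3-[(tert-butyldimethylsilyloxy)methyl]-3-(dimethoxymethyl)-4-(prop-1-en-2-yl)dihydrofuran-2(3H)-one, CH2OSi cis to isopropenyl | O=C1[C@](C(OC)OC)(CO[Si](C)(C)C(C)(C)C)[C@H](C(C)=C)CO1 | intermediate
8 | 4-[(tert-butyldimethylsilyloxy)methyl]-4-(dimethoxymethyl)-6-hydroxy-5-(prop-1-en-2-yl)hex-1-yn-3-one, C4 and C5 as in 7 | C#CC(=O)[C@](C(OC)OC)(CO[Si](C)(C)C(C)(C)C)[C@H](C(C)=C)CO | intermediate
9 | 5-[(tert-butyldimethylsilyloxy)methyl]-5-(dimethoxymethyl)-6-(prop-1-en-2-yl)-6,7-dihydrooxepin-4(5H)-one, CH2OSi cis to isopropenyl | O=C1C=COC[C@@H](C(C)=C)[C@@]1(C(OC)OC)CO[Si](C)(C)C(C)(C)C | intermediate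
10 | 5-(dimethoxymethyl)-5-(hydroxymethyl)-6-(prop-1-en-2-yl)-6,7-dihydrooxepin-4(5H)-one, same configuration | O=C1C=COC[C@@H](C(C)=C)[C@@]1(C(OC)OC)CO | intermediate
11 | 2,2,6-trimethyl-4H-1,3-dioxin-4-one | CC1=CC(=O)OC(C)(C)O1 | starting material
12 | 3-oxobutanoate (acetoacetate) ester of 10 | O=C1C=COC[C@@H](C(C)=C)[C@@]1(C(OC)OC)COC(=O)CC(C)=O | intermediate
13 | spiro δ-lactone with acetyl on C8 and methoxy on C9 (C8, C9 unassigned) | O=C1C=COC[C@@H](C(C)=C)[C@@]12COC(=O)C(C(C)=O)C2OC | intermediate (not isolated)
14 | spiro dienophile: 3-acetyl-5,6-dihydro-2H-pyran-2-one whose C5 is the spiro carbon C10 of the 6-isopropenyl-6,7-dihydrooxepin-4(5H)-one | O=C1C=COC[C@@H](C(C)=C)[C@@]12COC(=O)C(C(C)=O)=C2 | intermediate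
15 | buta-1,3-diene | C=CC=C | starting material
16 | Diels–Alder adduct: δ-lactone cis-fused to a cyclohexene (C12=C13), acetyl on C8 anti to C10, C11 on the face of the C1 carbonyl | O=C1C=COC[C@@H](C(C)=C)[C@@]12COC(=O)[C@@]3(C(C)=O)CC=CC[C@@H]23 | intermediate
17 | trimethylsilyl enol ether of the acetyl group of 16 | O=C1C=COC[C@@H](C(C)=C)[C@@]12COC(=O)[C@@]3(C(=C)O[Si](C)(C)C)CC=CC[C@@H]23 | intermediate (not isolated)
18 | bromoacetyl analogue of 16 | O=C1C=COC[C@@H](C(C)=C)[C@@]12COC(=O)[C@@]3(C(=O)CBr)CC=CC[C@@H]23 | intermediate
19 | spiro oxepinone δ-lactone fused to a bicyclo[3.2.1]octane with C15 ketone and C16 CH2 | O=C1C=COC[C@@H](C(C)=C)[C@@]12COC(=O)[C@@]34C[C@@H](CC[C@H]32)CC4=O | intermediate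
20 | 16-hydroxy-15-ketone of 19, epimers at C16 | O=C1C=COC[C@@H](C(C)=C)[C@@]12COC(=O)[C@@]34C[C@@H](CC[C@H]32)C(O)C4=O | intermediate
21 | 15,16-dione of 19 | O=C1C=COC[C@@H](C(C)=C)[C@@]12COC(=O)[C@@]34C[C@@H](CC[C@H]32)C(=O)C4=O | intermediate
22 | 16-hydroxy-16-methyl-15-ketone, hydroxyl toward the C11–C12 bridge, methyl exo; spiro 6-isopropenyl-6,7-dihydrooxepin-4(5H)-one intact | O=C1C=COC[C@@H](C(C)=C)[C@@]12COC(=O)[C@@]34C[C@@H](CC[C@H]32)[C@@](C)(O)C4=O | intermediate
23 | CNP0538153.1: 3,6-epoxy-16-hydroxy-1,15-dioxo-6,7-secokauran-7,20-olide skeleton, configuration as in the SMILES | CC1(C)[C@@H]2CC(=O)[C@]3(COC(=O)[C@@]45C[C@@H](CC[C@H]43)[C@@](C)(O)C5=O)[C@H]1CO2 | target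

**Step count and risks**

Total step count: 16. Longest linear sequence: 16 steps, from furan-2(5H)-one.

Steps most likely to fail:

Step 16. The tertiary radical may be reduced before it cyclizes (net hydrogenation to the isopropyl compound), or hydrogen-atom transfer may occur at the push–pull alkene. The fallback generates the same radical without a metal hydride. It sets out from 22: Markovnikov addition of anhydrous HCl (Et2O/CH2Cl2, −40 °C) to the isopropenyl group should give the tertiary chloride F1. Treatment with Bu3SnH and AIBN (PhH, 80 °C, syringe pump) abstracts chlorine in a chain process, and the known tin-mediated 5-exo cyclization onto the β-alkoxy enone comes back to the route at 23.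

Step 6. The seven-membered closure may be slower than trapping of the alkoxide as the five-membered lactol or intermolecular conjugate addition to the ynone (oligomers). The fallback replaces conjugate addition to the alkyne by vinylic substitution on a preset cis alkene. It sets out from 8: hydroiodination (LiI, AcOH, MeCN, rt) should give the (Z)-β-iodovinyl ketone F2. Intramolecular addition–elimination by the C6 alkoxide (Cs2CO3, PhMe, 60 °C, with CuI and 1,10-phenanthroline if needed) comes back to the route at 9.

Step 12. The α-keto radical may close in the 6-endo mode onto C12, leading to the bicyclo[2.2.2]octane skeleton, or be reduced without cyclizing. The fallback uses a chlorine atom on C12 as a removable regiocontrol element. It sets out from 14: Diels–Alder reaction with 2-chlorobuta-1,3-diene (ZnCl2 or thermal; the para orientation places chlorine on C12) should give the vinyl chloride adduct F3. Bromination as in step 11 gives the bromoacetyl vinyl chloride F4. With Bu3SnH and AIBN the α-keto radical should add only to the unsubstituted alkene carbon C13 (giving the α-chloroalkyl radical), which leads to the C12 chloro ketone F5. A further equivalent of Bu3SnH in PhMe at 110 °C removes the chlorine and comes back to the route at 19.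

Further compounds
F1 | step 16 | tertiary chloride of 22 (2-chloropropan-2-yl group on C5) | O=C1C=COC[C@@H](C(C)(C)Cl)[C@@]12COC(=O)[C@@]34C[C@@H](CC[C@H]32)[C@@](C)(O)C4=O
F2 | step 6 | (Z)-1-iodo-4-[(tert-butyldimethylsilyloxy)methyl]-4-(dimethoxymethyl)-6-hydroxy-5-(prop-1-en-2-yl)hex-1-en-3-one | I/C=C\C(=O)[C@](C(OC)OC)(CO[Si](C)(C)C(C)(C)C)[C@H](C(C)=C)CO
F3 | step 12 | 12-chloro analogue of Diels–Alder adduct 16 | O=C1C=COC[C@@H](C(C)=C)[C@@]12COC(=O)[C@@]3(C(C)=O)CC=C(Cl)C[C@@H]23
F4 | step 12 | 12-chloro analogue of bromoacetyl ketone 18 | O=C1C=COC[C@@H](C(C)=C)[C@@]12COC(=O)[C@@]3(C(=O)CBr)CC=C(Cl)C[C@@H]23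
F5 | step 12 | 12-chloro analogue of bicyclic ketone 19 (C12 unassigned) | O=C1C=COC[C@@H](C(C)=C)[C@@]12COC(=O)[C@@]34C[C@@H](C(Cl)C[C@H]32)CC4=O
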